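3.98 is the number we would give you first. Call it the reach: the natural logarithm of the share of the charge open to chains over the share still free when the flask stops. It is the mean of this logarithm over the last readings of the earlier runs, so it carries their scatter.

in all of them: initiator 31 µM

| flask | free monomer | transfer agent | protic impurity | remark | time |
|---|---|---|---|---|---|
| south-west | 0.0067 M | 1.1 mM | 0.55 mM | run made earlier |  |
| south-east | 0.010 M | 1.1 mM | 0.55 mM | run made earlier |  |
| east | 0.0078 M | 1.1 mM | 0.55 mM | run made earlier |  |
| Wednesday's | 0.011 M | 1.10 mM | 0.550 mM |  | 3.0 h |
| Friday's | 0.0080 M | 1.10 mM | 0.550 mM |  | 3.0 h |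

- south-west (time / min: monomer in chains / %, free monomer / %): 30.0: 85.0, 8.9; 60.0: 89.9, 2.8; 90.0: 90.7, 1.8; 120: 90.2, 1.7
- south-east (time / min: monomer in chains / %, free monomer / %): 10.0: 62.1, 32.6; 25.0: 86.3, 10.2; 50.0: 90.7, 3.6; 120: 92.2, 2.2
- east (time / min: monomer in chains / %, free monomer / %): 15.0: 73.5, 20.9; 40.0: 88.3, 4.5; 80.0: 91.1, 1.7; 120: 91.0, 1.4

(each reading ± 0.5 percentage points)

- which of the two ends with the longer chains by the average number of monomer units in a chain (chains begun, living or dead) ("neither" if they lie within 10%) (Wednesday's / Friday's / neither)
- average number of monomer units in a chain (chains begun, living or dead) at the end, Wednesday's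
- average number of monomer units in a chain (chains begun, living or dead) at the end, Friday's

- the average divides the monomer in chains by the number of chains begun, living and dead together
- what was read earlier has a scatter of 0.5 percentage points, one standard deviation
- steps thought possible: free monomer + initiator -> living end + monomer in chains; free monomer + living end -> monomer in chains + living end; living end + transfer agent -> dead chain; initiator -> spent initiator; protic impurity + free monomer -> quenched substrate
- the earlier runs do not show the number of chains; that part of a forecast is a guess

The open share is what the protic impurity leaves. At the last south-east reading, chains and free monomer add up to 94.4%, and one minus the impurity's fraction of the charge is 94.5%. The transfer agent stands at 1.10 mM against 31 µM of initiator, so we treat the death of living ends as pseudo-first-order. By the steps proposed, with the number of chains held, the reach then goes as one over the transfer agent, though the earlier runs share one charge of it and do not test this.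

For Wednesday's, the open share is 95.0% and the free share at the stop is 1.77%. Taking one chain per initiator, which is our guess, the length is 331. For Friday's, the same reckoning gives 93.1%, 1.74% and 236, so Wednesday's is longer. Your forecast also names Wednesday's, with 365 against 265, on the ground that “the number of chains barely depends on monomer charge”. Our Wednesday's figure is lower, and so is our Friday's.

The flask gives Wednesday's, with 336 against 241, and the forecast held within its tolerance. Wednesday's has 93.8% of its charge in chains after 3.00 h. The reach put 1.77% free at the stop, and Wednesday's holds 1.23%.

    free monomer + initiator → living end + monomer in chains (k = 3.80 L mol⁻¹ s⁻¹)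
    free monomer + living end → monomer in chains + living end, rate k2*[living end]*[free monomer] (k = 69.0 L mol⁻¹ s⁻¹)
    living end + transfer agent → dead chain (kL = 0.450 L mol⁻¹ s⁻¹)
    initiator → spent initiator (k = 3.80 × 10⁻⁴ s⁻¹)
    protic impurity + free monomer → quenched substrate (k = 0.830 L mol⁻¹ s⁻¹)

Now take Wednesday's with 0.0044 M of transfer agent. The reach falls to 0.995, which leaves 35.1% free and a length of 213. The computed flask leaves 32.0% free and gives 226.

(All runs were generated by integration with constants of no real substance; noise was put on by code.)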